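**Plan**

- Retrosynthetic cuts, in order: N–H and both O–H are masked (N-SEM, two O-methyl). C2–O and C4–O of the benzene ring (ring A) go back to C–F. Then the bond from C1 of ring A to the carbonyl carbon is cut, and last the C3–CH2 bond to the 4-methylpentyl chain.
- Enabling feature: on ring A the oxygens at C2 and C4 lie ortho and para to the aroyl carbon on C1, so each can enter as methoxide displacing fluoride, with the ketone as electron sink. The same two fluorines acidify C3–H (flanked by both) and then C1–H (next to C2–F).
- Forward order: 1,3-difluorobenzene receives the chain at C3 (lithiation, alkylation). It then receives the ketone at C1 (lithiation, acylation by the N-SEM Weinreb amide of 4,5-dichloropyrrole-2-carboxylic acid), then both methoxy groups. SEM and the methyl groups come off last.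
- No ring is built: ring A and the dichloropyrrole (ring B) are bought intact and joined through the carbonyl carbon.
- The target has no stereocentre and no configured double bond, so no stereocontrol is needed.

Key step: step 5

Remark: ring A is numbered C1 (ketone), C2 (O), C3 (4-methylpentyl), C4 (O), C5, C6. Commercial n-Bu4NF solution is assumed to hold enough water to protonate the pyrrolide as it forms in step 6.

**Step 1**
Reactants: 1 1,3-difluorobenzene; 2 1-bromo-4-methylpentane
Product: 4 1,3-difluoro-2-(4-methylpentyl)benzene, via 2,6-difluorophenyllithium 3 (not isolated)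
Conditions: n-BuLi (1.05 equiv), THF, −78 °C; then 2 (1.2 equiv), DMPU, −78 °C, slow warming to rt
Reagents that add atoms: none
Why: Directed ortho-metalation removes the most acidic proton of 1, the one between the two fluorines, and the cold aryllithium is then alkylated by the primary bromide in an SN2 reaction that DMPU accelerates.

**Step 2**
Reactants: 5 4,5-dichloro-1H-pyrrole-2-carboxylic acid
Product: 7 4,5-dichloro-N-methoxy-N-methyl-1H-pyrrole-2-carboxamide, via acyl imidazolide 6 (not isolated)
Conditions: CDI (1.1 equiv), THF, rt until gas evolution ends; then MeNHOMe·HCl (1.3 equiv), rt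
Reagents that add atoms: N,O-dimethylhydroxylamine hydrochloride, CNOC.Cl
Why: Amide coupling through the acyl imidazolide is a standard way to Weinreb amides, and the weakly nucleophilic pyrrole N–H does not interfere at room temperature.

**Step 3**
Reactants: 7 4,5-dichloro-N-methoxy-N-methyl-1H-pyrrole-2-carboxamide
Product: 9 4,5-dichloro-N-methoxy-N-methyl-1-(2-trimethylsilylethoxymethyl)pyrrole-2-carboxamide, via sodium pyrrolide 8 (not isolated)
Conditions: NaH, DMF, 0 °C; then SEMCl, 0 °C to rt
Reagents that add atoms: 2-(trimethylsilyl)ethoxymethyl chloride (SEMCl), C[Si](C)(C)CCOCCl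
Why: N-alkylation of the acidic acylpyrrole N–H installs a group with no acidic proton that withstands aryllithium and methoxide and later keeps the ketone a neutral acceptor.

**Step 4**
Reactants: 4 1,3-difluoro-2-(4-methylpentyl)benzene; 9 4,5-dichloro-N-methoxy-N-methyl-1-(2-trimethylsilylethoxymethyl)pyrrole-2-carboxamide
Product: 12 [4,5-dichloro-1-(2-trimethylsilylethoxymethyl)pyrrol-2-yl][2,4-difluoro-3-(4-methylpentyl)phenyl]methanone, via aryllithium 10 (not isolated), via lithium chelate 11 (not isolated)
Conditions: 4 (1.2 equiv), s-BuLi (1.1 equiv), THF, −78 °C; then 9 (1.0 equiv), −78 to −40 °C; sat. aq. NH4Cl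
Reagents that add atoms: none
Why: A second directed ortho-metalation takes place at the only kind of C–H next to fluorine (the two such sites of 4 are equivalent), and the Weinreb ketone synthesis stops at the ketone because chelate 11 persists until the quench.

**Step 5**
Reactants: 12 [4,5-dichloro-1-(2-trimethylsilylethoxymethyl)pyrrol-2-yl][2,4-difluoro-3-(4-methylpentyl)phenyl]methanone; 13 sodium methoxide
Product: 15 [4,5-dichloro-1-(2-trimethylsilylethoxymethyl)pyrrol-2-yl][2,4-dimethoxy-3-(4-methylpentyl)phenyl]methanone, via 2-fluoro-4-methoxy monoether 14 (not isolated)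
Conditions: NaOMe (6 equiv), dry DMSO, 25 °C, then 90 °C
Reagents that add atoms: sodium methoxide 13, C[O-].[Na+]
Why: This is nucleophilic aromatic substitution by addition–elimination: methoxide adds first to the less crowded C4 and then to C2 of ring A, each time giving a Meisenheimer anion whose charge rests on the C1 carbonyl oxygen, and fluoride leaves, so the C4–O and C2–O bonds form in turn through 14. The closest known reactions are alkoxide and aryloxide displacements on 2,4-difluorophenyl ketones, which run cleanly enough at both positions to be used in polycondensation. The first methoxy group donates into the carbonyl group, so the second displacement should need heat and excess methoxide in a dipolar aprotic solvent. No ring is closed and no stereocentre is formed. The selectivity needed is attack at the two C–F carbons rather than at the C–Cl carbons of ring B or productively at the carbonyl carbon: fluoride on a ketone-activated benzene is by far the better SNAr leaving group, the electron-rich pyrrole cannot stabilise an anionic adduct, and addition to the non-enolisable ketone is reversible. The SEM group keeps nitrogen from becoming a pyrrolide, whose charge would flow into the carbonyl group and switch off the activation.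

**Step 6**
Reactants: 15 [4,5-dichloro-1-(2-trimethylsilylethoxymethyl)pyrrol-2-yl][2,4-dimethoxy-3-(4-methylpentyl)phenyl]methanone
Product: 16 (4,5-dichloro-1H-pyrrol-2-yl)[2,4-dimethoxy-3-(4-methylpentyl)phenyl]methanone
Conditions: n-Bu4NF (1 M in THF, commercial, 5 equiv), THF, 65 °C
Reagents that add atoms: none
Why: Fluoride-induced SEM cleavage (attack at silicon, then loss of ethene and formaldehyde) is favoured because the 2-acyl-4,5-dichloropyrrolide is a good leaving group, while the aryl methyl ethers, the ketone and the C–Cl bonds are inert to fluoride.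

**Step 7**
Reactants: 16 (4,5-dichloro-1H-pyrrol-2-yl)[2,4-dimethoxy-3-(4-methylpentyl)phenyl]methanone
Product: 18 (4,5-dichloro-1H-pyrrol-2-yl)[2,4-dihydroxy-3-(4-methylpentyl)phenyl]methanone (target CNP0317757.0), via bis(dibromoboryloxy) ketone 17 (not isolated)
Conditions: BBr3 (6 equiv), CH2Cl2, −78 °C to rt; then H2O, 0 °C
Reagents that add atoms: none
Why: In this Lewis-acid aryl methyl ether cleavage BBr3 binds each ether oxygen, bromide removes the methyl group (the C2 ether is helped by chelation to the ketone), and hydrolysis of 17 frees both phenols without touching the ketone, C–Cl bonds, pyrrole N–H or alkyl chain.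

**Compound list**

| No. | Name | SMILES | Role |
|---|---|---|---|
| 1 | 1,3-difluorobenzene | Fc1cccc(F)c1 | starting material |
| 2 | 1-bromo-4-methylpentane | CC(C)CCCBr | starting material |
| 3 | 2,6-difluorophenyllithium | [Li]c1c(F)cccc1F | intermediate (not isolated) |
| 4 | 1,3-difluoro-2-(4-methylpentyl)benzene | CC(C)CCCc1c(F)cccc1F | intermediate |
| 5 | 4,5-dichloro-1H-pyrrole-2-carboxylic acid | OC(=O)c1cc(Cl)c(Cl)[nH]1 | starting material |
| 6 | (4,5-dichloro-1H-pyrrol-2-yl)(imidazol-1-yl)methanone | O=C(c1cc(Cl)c(Cl)[nH]1)n1ccnc1 | intermediate (not isolated) |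
| 7 | 4,5-dichloro-N-methoxy-N-methyl-1H-pyrrole-2-carboxamide | CON(C)C(=O)c1cc(Cl)c(Cl)[nH]1 | intermediate |
| 8 | sodium salt of 7 (sodium pyrrolide) | CON(C)C(=O)c1cc(Cl)c(Cl)[n-]1.[Na+] | intermediate (not isolated) |
| 9 | 4,5-dichloro-N-methoxy-N-methyl-1-(2-trimethylsilylethoxymethyl)pyrrole-2-carboxamide | CON(C)C(=O)c1cc(Cl)c(Cl)n1COCC[Si](C)(C)C | intermediate |
| 10 | [2,4-difluoro-3-(4-methylpentyl)phenyl]lithium | [Li]c1ccc(F)c(CCCC(C)C)c1F | intermediate (not isolated) |
| 11 | lithium alkoxide (chelate) from addition of 10 to 9, racemic | [Li+].[O-]C(N(C)OC)(c1ccc(F)c(CCCC(C)C)c1F)c1cc(Cl)c(Cl)n1COCC[Si](C)(C)C | intermediate (not isolated) |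
| 12 | [4,5-dichloro-1-(2-trimethylsilylethoxymethyl)pyrrol-2-yl][2,4-difluoro-3-(4-methylpentyl)phenyl]methanone | CC(C)CCCc1c(F)ccc(C(=O)c2cc(Cl)c(Cl)n2COCC[Si](C)(C)C)c1F | intermediate |
| 13 | sodium methoxide | C[O-].[Na+] | starting material |
| 14 | [4,5-dichloro-1-(2-trimethylsilylethoxymethyl)pyrrol-2-yl][2-fluoro-4-methoxy-3-(4-methylpentyl)phenyl]methanone | CC(C)CCCc1c(OC)ccc(C(=O)c2cc(Cl)c(Cl)n2COCC[Si](C)(C)C)c1F | intermediate (not isolated) |
| 15 | [4,5-dichloro-1-(2-trimethylsilylethoxymethyl)pyrrol-2-yl][2,4-dimethoxy-3-(4-methylpentyl)phenyl]methanone | CC(C)CCCc1c(OC)ccc(C(=O)c2cc(Cl)c(Cl)n2COCC[Si](C)(C)C)c1OC | intermediate |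
| 16 | (4,5-dichloro-1H-pyrrol-2-yl)[2,4-dimethoxy-3-(4-methylpentyl)phenyl]methanone | CC(C)CCCc1c(OC)ccc(C(=O)c2cc(Cl)c(Cl)[nH]2)c1OC | intermediate |
| 17 | (4,5-dichloro-1H-pyrrol-2-yl)[2,4-bis(dibromoboryloxy)-3-(4-methylpentyl)phenyl]methanone | CC(C)CCCc1c(OB(Br)Br)ccc(C(=O)c2cc(Cl)c(Cl)[nH]2)c1OB(Br)Br | intermediate (not isolated) |
| 18 | (4,5-dichloro-1H-pyrrol-2-yl)[2,4-dihydroxy-3-(4-methylpentyl)phenyl]methanone | CC(C)CCCc1c(O)ccc(C(=O)c2cc(Cl)c(Cl)[nH]2)c1O | target |

Total step count: 7
Longest linear sequence: 6 steps (steps 2, 3, 4, 5, 6, 7, counted from 5)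

**Steps most likely to fail**

**1. Step 5 (key step).**
- What may go wrong:
  - The sequence may stall after the first displacement, because the new methoxy group weakens the acceptor and ring A twists out of conjugation with the carbonyl group.
  - Hot methoxide may also demethylate the monoether, strip the SEM group, or cleave the aryl–carbonyl bond in a Haller–Bauer-type scission. Each of these ends the substitution.
- Fallback: the ring oxygens are bought with the arene instead of being introduced by substitution. It sets out from 2 and 9 and rejoins the route at 15.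
  - Commercial 1,3-dimethoxybenzene is lithiated between the methoxy groups with n-BuLi in THF at 0 °C to give 2,6-dimethoxyphenyllithium F1. This species is thermally robust and is alkylated by 2 between rt and reflux to give 1,3-dimethoxy-2-(4-methylpentyl)benzene F2.
  - NBS in MeCN at 0 °C brominates para to one methoxy group and gives 1-bromo-2,4-dimethoxy-3-(4-methylpentyl)benzene F3.
  - Bromine–lithium exchange with n-BuLi in THF at −78 °C gives [2,4-dimethoxy-3-(4-methylpentyl)phenyl]lithium F4. This adds to 9 to form the dimethoxyaryl lithium chelate F5, and aqueous NH4Cl releases 15.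

**2. Step 1.**
- What may go wrong: SN2 alkylation of the weakly nucleophilic, doubly ortho-fluorinated aryllithium may be slower than its loss of LiF on warming (aryne formation and oligomerisation). The bromide may also undergo elimination.
- Fallback: carbonyl addition at −78 °C, with the oxygen removed afterwards. It sets out from 1 by way of 3 and rejoins at 4.
  - 3 is trapped at −78 °C with commercial 4-methylpentanal to give racemic 1-(2,6-difluorophenyl)-4-methylpentan-1-ol F6.
  - p-TsOH in refluxing toluene with removal of water gives 1,3-difluoro-2-[(E)-4-methylpent-1-enyl]benzene F7.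
  - H2 over Pd/C in EtOAc saturates the alkene to give 4.

**3. Step 4.**
- What may go wrong: addition to the hindered, N-substituted Weinreb amide may be slow. That leaves time for LiF loss from the ortho-fluoroaryllithium, proton transfer from ring B or the SEM methylene, or base-induced breakdown of the N-methoxy amide.
- Fallback: a smaller and more electrophilic aldehyde is used and the oxidation level is corrected afterwards. It sets out from 9 and 10 and rejoins at 12.
  - 9 is reduced with i-Bu2AlH in THF at −78 °C to 4,5-dichloro-1-(2-trimethylsilylethoxymethyl)pyrrole-2-carbaldehyde F8.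
  - 10 adds to it at −78 °C to give racemic [4,5-dichloro-1-(2-trimethylsilylethoxymethyl)pyrrol-2-yl][2,4-difluoro-3-(4-methylpentyl)phenyl]methanol F9.
  - MnO2 in CH2Cl2 oxidises this doubly activated carbinol to 12.

**Further compounds**
F1 | step 5 | 2,6-dimethoxyphenyllithium | [Li]c1c(OC)cccc1OC
F2 | step 5 | 1,3-dimethoxy-2-(4-methylpentyl)benzene | COc1cccc(OC)c1CCCC(C)C
F3 | step 5 | 1-bromo-2,4-dimethoxy-3-(4-methylpentyl)benzene | COc1ccc(Br)c(OC)c1CCCC(C)C
F4 | step 5 | [2,4-dimethoxy-3-(4-methylpentyl)phenyl]lithium | [Li]c1ccc(OC)c(CCCC(C)C)c1OC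
F5 | step 5 | dimethoxyaryl lithium chelate (lithium alkoxide from addition of F4 to 9, racemic) | [Li+].[O-]C(N(C)OC)(c1ccc(OC)c(CCCC(C)C)c1OC)c1cc(Cl)c(Cl)n1COCC[Si](C)(C)C
F6 | step 1 | 1-(2,6-difluorophenyl)-4-methylpentan-1-ol (racemic) | CC(C)CCC(O)c1c(F)cccc1F
F7 | step 1 | 1,3-difluoro-2-[(E)-4-methylpent-1-enyl]benzene | CC(C)C/C=C/c1c(F)cccc1F
F8 | step 4 | 4,5-dichloro-1-(2-trimethylsilylethoxymethyl)pyrrole-2-carbaldehyde | O=Cc1cc(Cl)c(Cl)n1COCC[Si](C)(C)C
F9 | step 4 | [4,5-dichloro-1-(2-trimethylsilylethoxymethyl)pyrrol-2-yl][2,4-difluoro-3-(4-methylpentyl)phenyl]methanol (racemic) | OC(c1ccc(F)c(CCCC(C)C)c1F)c1cc(Cl)c(Cl)n1COCC[Si](C)(C)C
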